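Which flask gives you more product, violet in its shorter time or ochre in its longer one?

| setting | eta | zeta | violet | ochre |
|---|---|---|---|---|
| substrate | 0.066 M | 0.27 M | 0.40 M | 0.11 M |
| free catalyst | 11 mM | 11 mM | 11 mM | 11 mM |
| temperature | −5 °C | 8 °C | 15 °C | 0 °C |
| remark | run made earlier | run made earlier |  |  |
| time |  |  | 2.0 h | 3.0 h |

| run | time / h | product / % |
|---|---|---|
| eta | 0.250 | 11.9 |
| eta | 0.417 | 20.1 |
| eta | 0.833 | 39.7 |
| eta | 1.50 | 59.5 |
| eta | 3.00 | 78.2 |
| zeta | 0.250 | 27.0 |
| zeta | 0.833 | 65.9 |
| zeta | 1.33 | 78.0 |
| zeta | 2.00 | 88.2 |
| zeta | 3.00 | 92.5 |

(standard deviation of a reading: 1 percentage point)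

1. the winner by amount of product, in percent of the substrate charged; "neither" if no more than 2 percentage points parts them (violet / ochre / neither)
2. how much product is there at the end, in percent of the substrate charged: violet
3. how much product is there at the end, in percent of the substrate charged: ochre

Turn the question round and ask what ochre would need. Replace each curve by its mean: the natural logarithm of the charge over the fraction left, divided by the time. The last readings give 0.508 /h for eta and 0.863 /h for zeta. Equal product means equal constant times time, so for a tie violet's constant must stand at 1.50 times ochre's.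

Going from eta to zeta, −5 °C to 8 °C, multiplies the constant by 1.70. Ochre to violet, 0 °C to 15 °C, is a wider step, and the substrate charge rises in both pairs by similar factors, 4.09 and 3.64. Stretching the factor geometrically, I get 1.85, larger than the tie needs.

Placed the same way between the runs, ochre gets 0.623 /h, its mean rate constant. Placed the same way at its own temperature, violet gets 1.15 /h. My own reckoning, each constant with its own flask's time, then gives ochre 84.6 % and violet 90.0 %. The error of the mean lies against violet: zeta's constant up to 2.00 h is 1.07 /h, larger than up to 3.00 h.

The forecast says violet, with 92 % for violet and 84 % for ochre, noting that late on “the catalyst is dying, the product inhibits, or an equilibrium plateau is near”. Its violet stands higher than mine, its ochre lower.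

The flask gives violet: violet 93.4 %, ochre 86.3 %.

    substrate + free catalyst ⇌ catalyst intermediate A (K = 17.0 /M, k = 2.27 /M/min, Ea = 45.0 kJ/mol, ΔH = −43.0 kJ/mol)
    catalyst intermediate A → catalyst intermediate B (k = 1.55 /min, Ea = 75.0 kJ/mol)
    catalyst intermediate B → free catalyst + product (k = 0.542 /min, Ea = 84.0 kJ/mol)
    2 free catalyst → spent catalyst (k = 0.663 /M/min, Ea = 50.0 kJ/mol)
    (constants at 0 °C)

Ochre's result means a mean rate constant of 0.662 /h, close to the 0.623 /h carried from the runs. That mean hides a falling rate: at 3.00 h spent catalyst holds 64.4 % of the catalyst charged. Without the step to it ochre reaches 97.0 % instead of 86.3 %, and read at 30.0 h it gives 99.6 %, so loss of catalyst within the reading time is part of what stops ochre short.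

Read ochre at 50 min instead: 0.623 /h gives 40.5 %, and that flask stands at 48.7 %, more than the mean gives.

The readings were generated by integration with made-up constants, noise included.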